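## Retrosynthetic overview

1. **Feature used.** On the tetrahydropyran (O1, C2–C6), the C2 aryl, the C3 CH2–CH=CHAr arm and the C5 CH(OH)Ar arm all lie on one face. The C3 and C5 arms are 1,3-cis across C4, so the first alkene carbon of the C3 arm and the carbinol carbon of the C5 arm can be tied together as a C=C. This gives a cyclohexene spanning C3–C4–C5, that is, a 2,6-diaryl-3-oxabicyclo[3.3.1]non-6-ene.
2. **Disconnections.** Phenol deprotection; carbinol by CBS reduction of the C5 aryl ketone; (E)-alkene by Julia–Kocienski olefination of the C3 CH2CHO arm; keto-aldehyde by ozonolysis of the bicyclic styrene C=C, a bond absent from the target; C5–C6 bond by Prins closure of a MOM ether onto a 4-arylcyclohexene.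
3. **Prins precursor.** It comes from aryl Grignard addition, oxidation and CBS reduction on (S)-4-arylcyclohex-3-enecarbaldehyde, the organocatalytic Diels–Alder adduct of a 2-arylbutadiene and acrolein.
4. **Ring order.** The cyclohexene is made first (Diels–Alder). The tetrahydropyran is closed onto it second, giving the bicycle. The cyclohexene is cut open third, so only the tetrahydropyran remains.

Key step: step 10

Abbreviations: TBS = tert-butyldimethylsilyl; Piv = pivaloyl; MOM = methoxymethyl; PT = 1-phenyl-1H-tetrazol-5-yl. C2–C6 are tetrahydropyran positions of the target.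

Assumption: the sense of induction of the imidazolidinone catalyst follows its usual shielding model, in which the (5S)-catalyst leads to (R)-4-substituted cyclohex-3-enecarbaldehydes, so the (5R)-catalyst is specified; if a correlation shows the opposite sense, the other catalyst enantiomer is used and nothing else changes.

## Route

Step 1
Reactants: 1 4'-hydroxyacetophenone
Product: 2 4'-(tert-butyldimethylsilyloxy)acetophenone
Conditions: TBSCl, imidazole, DMF, rt
Reagents that add atoms: tert-butyldimethylsilyl chloride, CC(C)(C)[Si](C)(C)Cl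
Why: Imidazole-promoted O-silylation of a phenol masks the acidic OH for the Grignard step, and the aryl silyl ether tolerates mild acid and cold Lewis acid while keeping this ring electron-rich for the later cation.

Step 2
Reactants: 2 4'-(tert-butyldimethylsilyloxy)acetophenone
Product: 3 (±)-2-[4-(TBSO)phenyl]but-3-en-2-ol
Conditions: CH2=CHMgBr, THF, −78 → 0 °C; aq NH4Cl
Reagents that add atoms: vinylmagnesium bromide, C=C[Mg]Br
Why: Grignard 1,2-addition to an aryl methyl ketone, in which the new tertiary centre is racemic and is removed again in the next step.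

Step 3
Reactants: 3 (±)-2-[4-(TBSO)phenyl]but-3-en-2-ol
Product: 4 2-[4-(TBSO)phenyl]buta-1,3-diene
Conditions: PPTS (cat.), BHT (trace), 4 Å MS, toluene, 70 °C; used at once
Reagents that add atoms: none
Why: Acid-catalysed E1 dehydration, because the tertiary, allylic and 4-silyloxybenzylic alcohol ionises under very mild acid and loses a methyl proton to give the 2-aryl diene, while the inhibitor and immediate use limit dimerisation.

Step 4
Reactants: 4 2-[4-(TBSO)phenyl]buta-1,3-diene; 5 acrolein
Product: 6 (1S)-4-[4-(TBSO)phenyl]cyclohex-3-ene-1-carbaldehyde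
Conditions: (5R)-5-benzyl-2,2,3-trimethylimidazolidin-4-one·HCl (20 mol %), MeNO2/H2O 95:5, 0 °C; aldehyde used promptly
Reagents that add atoms: none
Why: Iminium-catalysed enantioselective Diels–Alder reaction, in which the chiral amine lowers the acrolein LUMO, its benzyl group blocks one face of the E-iminium ion so that C1 (the future C3) forms as S, and the larger HOMO coefficient at C1 of the 2-aryl diene gives the 1,4 ("para") regioisomer.

Step 5
Reactants: 7 4-iodophenol
Product: 8 4-iodophenyl pivalate
Conditions: PivCl, Et3N, DMAP (cat.), CH2Cl2, 0 °C → rt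
Reagents that add atoms: pivaloyl chloride, CC(C)(C)C(=O)Cl
Why: DMAP-catalysed O-acylation gives a bulky, electron-withdrawing ester that tolerates the magnesium reagent at low temperature and later makes the C2 aryl a poor cation stabiliser, which protects the benzylic C2–O bond in step 10.

Step 6
Reactants: 8 4-iodophenyl pivalate; 6 (1S)-4-[4-(TBSO)phenyl]cyclohex-3-ene-1-carbaldehyde
Product: 10 4-{hydroxy[(1S)-4-(4-TBSO-phenyl)cyclohex-3-en-1-yl]methyl}phenyl pivalate (both carbinol epimers), via 4-(pivaloyloxy)phenylmagnesium chloride 9 (not isolated)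
Conditions: 8, iPrMgCl·LiCl, THF, −40 °C; then 6, −40 → −20 °C; aq NH4Cl
Reagents that add atoms: none
Why: Iodine–magnesium exchange outruns attack on the hindered ester at −40 °C and the aryl Grignard adds 1,2 to the aldehyde faster than it enolises it, and the uncontrolled carbinol centre does not matter because step 7 erases it.

Step 7
Reactants: 10 carbinol epimer mixture
Product: 11 4-{[(1S)-4-(4-TBSO-phenyl)cyclohex-3-en-1-yl]carbonyl}phenyl pivalate
Conditions: Dess–Martin periodinane, CH2Cl2, 0 °C → rt
Reagents that add atoms: none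
Why: Dess–Martin oxidation converges both epimers on one ketone under nearly neutral conditions, so the styrene, silyl ether, ester and alpha stereocentre should stay intact.

Step 8
Reactants: 11 aryl cyclohexenyl ketone
Product: 12 4-{(R)-hydroxy[(1S)-4-(4-TBSO-phenyl)cyclohex-3-en-1-yl]methyl}phenyl pivalate
Conditions: Me-CBS (20 mol %, the enantiomer that gives 12), catecholborane, toluene, −78 → −40 °C; MeOH, pH 7 buffer; chromatography
Reagents that add atoms: none
Why: In this Corey–Bakshi–Shibata reduction the ketone binds the ring boron with the aryl group as the large substituent and hydride arrives from the coordinated borane on the face set by the catalyst enantiomer to give the (R)-carbinol (future C2), cold catecholborane spares the trisubstituted styrene, and under reagent control the minor enantiomer of 11 becomes a separable diastereomer, so purification should also raise enantiopurity.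

Step 9
Reactants: 12 (R)-carbinol
Product: 13 4-{(R)-(methoxymethoxy)[(1S)-4-(4-TBSO-phenyl)cyclohex-3-en-1-yl]methyl}phenyl pivalate
Conditions: MOMCl, iPr2NEt, TBAI (cat.), CH2Cl2, 0 °C → rt
Reagents that add atoms: chloromethyl methyl ether, COCCl
Why: O-Alkylation of the secondary alcohol with the reactive alpha-chloro ether gives the formaldehyde acetal without touching either stereocentre, and its OCH2 carbon is the future C6.

Step 10
Reactants: 13 MOM ether
Product: 16 4-{(1S,2R,5S)-6-[4-(TBSO)phenyl]-3-oxabicyclo[3.3.1]non-6-en-2-yl}phenyl pivalate, via oxocarbenium triflate 14 (not isolated), via tertiary benzylic cation 15 (not isolated)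
Conditions: TMSOTf (1.2 equiv), 2,6-di-tert-butyl-4-methylpyridine (1.5 equiv), CH2Cl2 (0.01 M), −78 → −40 °C; Et3N, aq NaHCO3
Reagents that add atoms: none
Why: TMSOTf silylates the outer methoxy oxygen of 13 and expels MeOTMS to leave the formaldehyde-type oxocarbenium 14, whose CH2 carbon is attacked by the unsubstituted styrene carbon to form the C5–C6 bond and the tertiary 4-silyloxybenzylic cation 15, which gives up a proton to the hindered pyridine. This is an acetal-initiated Prins (oxonium-ene type) cyclisation, and the closest known cases are the condensation of cyclohex-3-enylmethanols with aldehydes to 3-oxabicyclo[3.3.1]nonenes and the Lewis-acid ionisation of MOM ethers onto alkenes. The tetrahydropyran closes through a six-membered chair-like array that is endo for the C=O+ bond and exo for the C=C bond, since only the CH carbon of the alkene enters the new ring. The single new stereocentre, bridgehead C5, is fixed by the tether: the arm on the existing ring centre reaches the alkene only from its own face when pseudoaxial, so C3 and C5 end up cis (diaxial on the new chair), while the preset (R)-carbinol carbon places its aryl group equatorial on the same face as the three-carbon bridge. Bonding to the CH carbon rather than the aryl-bearing carbon follows from charge development at the aryl-stabilised position and from six- versus seven-membered closure; the new C=C can only form toward the CH2 because the other neighbour of the cation is a bridgehead (Bredt's rule); the C2–O bond is kept intact by the electron-poor pivaloyloxyphenyl group and the acid scavenger.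

Step 11
Reactants: 16 bicyclic styrene
Product: 18 4-{(2R,3R,5R)-5-[4-(TBSO)benzoyl]-3-(2-oxoethyl)tetrahydro-2H-pyran-2-yl}phenyl pivalate, via secondary ozonide 17 (not isolated)
Conditions: O3, CH2Cl2, −78 °C (Sudan Red 7B end point); PPh3, −78 °C → rt; used without storage
Reagents that add atoms: ozone, [O-][O+]=O
Why: Ozonolysis with reductive work-up cleaves the electron-rich trisubstituted alkene far faster than either arene when dosed to an indicator end point, and it releases an aryl ketone on C5 and an aldehyde on the C3 arm under neutral conditions that should not epimerise C5.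

Step 12
Reactants: 19 4-hydroxybenzaldehyde
Product: 20 4-(tert-butyldimethylsilyloxy)benzaldehyde
Conditions: TBSCl, imidazole, DMF, rt
Reagents that add atoms: tert-butyldimethylsilyl chloride, CC(C)(C)[Si](C)(C)Cl
Why: Imidazole-promoted O-silylation of the phenol gives the same protecting group as on the ketone aryl ring, so both can be removed together at the end.

Step 13
Reactants: 20 4-(TBSO)benzaldehyde
Product: 21 [4-(TBSO)phenyl]methanol
Conditions: NaBH4, MeOH, 0 °C
Reagents that add atoms: none
Why: Borohydride reduction of an aromatic aldehyde is fast at 0 °C, so the aryl silyl ether sees methanolic base only briefly.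

Step 14
Reactants: 21 [4-(TBSO)phenyl]methanol
Product: 22 5-{[4-(TBSO)benzyl]sulfanyl}-1-phenyl-1H-tetrazole
Conditions: 1-phenyl-1H-tetrazole-5-thiol, PPh3, DIAD, THF, 0 °C → rt
Reagents that add atoms: 1-phenyl-1H-tetrazole-5-thiol, Sc1nnnn1-c1ccccc1
Why: Mitsunobu thioetherification, in which the acidic heteroaryl thiol is an ideal pronucleophile and the primary benzylic oxyphosphonium salt is displaced cleanly at sulfur.

Step 15
Reactants: 22 PT sulfide
Product: 23 5-{[4-(TBSO)benzyl]sulfonyl}-1-phenyl-1H-tetrazole
Conditions: mCPBA (excess), CH2Cl2, 0 °C → rt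
Reagents that add atoms: 3-chloroperoxybenzoic acid, O=C(OO)c1cccc(Cl)c1
Why: Peracid oxidation takes the sulfide through the sulfoxide to the sulfone, and the molecule has no other oxidisable site because the silyl-protected arene is inert to the peracid.

Step 16
Reactants: 23 PT sulfone; 18 keto-aldehyde
Product: 25 4-{(2R,3S,5R)-5-[4-(TBSO)benzoyl]-3-[(2E)-3-(4-TBSO-phenyl)prop-2-en-1-yl]tetrahydro-2H-pyran-2-yl}phenyl pivalate, via potassium sulfonyl carbanion 24 (not isolated)
Conditions: 23, KHMDS, 18-crown-6, THF, −78 °C; then 18, −78 → −30 °C; aq NH4Cl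
Reagents that add atoms: none
Why: In this Julia–Kocienski olefination the preformed stabilised carbanion adds to the aldehyde much faster than to the hindered, conjugated aryl ketone and is too weak a base to enolise at C5, while cation sequestration makes the addition reversible so that Smiles rearrangement and anti elimination of the faster-reacting adduct should favour the (E)-styrene.

Step 17
Reactants: 25 (E)-cinnamyl aryl ketone
Product: 26 4-{(2R,3S,5R)-5-[(R)-hydroxy(4-TBSO-phenyl)methyl]-3-[(2E)-3-(4-TBSO-phenyl)prop-2-en-1-yl]tetrahydro-2H-pyran-2-yl}phenyl pivalate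
Conditions: Me-CBS (30 mol %, whichever enantiomer leads to 26), catecholborane, toluene, −78 → −30 °C; MeOH, pH 7 buffer; chromatography
Reagents that add atoms: none
Why: This second Corey–Bakshi–Shibata reduction again has aryl as the large group, the chosen catalyst enantiomer should deliver the (R)-carbinol under reagent control, the non-basic medium leaves C5 untouched, cold catecholborane does not hydroborate the styrene, and any epimer is a separable diastereomer.

Step 18
Reactants: 26 protected carbinol
Product: 27 4-{(2R,3S,5R)-5-[(R)-hydroxy(4-hydroxyphenyl)methyl]-3-[(2E)-3-(4-hydroxyphenyl)prop-2-en-1-yl]tetrahydro-2H-pyran-2-yl}phenyl pivalate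
Conditions: TBAF, AcOH (1:1), THF, 0 °C
Reagents that add atoms: none
Why: Fluoride-induced cleavage of both aryl silyl ethers is driven by the Si–F bond, and the acetic acid buffer keeps the liberated phenols protonated so that no acyl transfer and no quinone methide formation at the 4-hydroxybenzylic alcohol should occur.

Step 19
Reactants: 27 bis-phenol pivalate
Product: 28 CNP0182155.1, 4-{(2R,3S,5R)-5-[(R)-hydroxy(4-hydroxyphenyl)methyl]-3-[(2E)-3-(4-hydroxyphenyl)prop-2-en-1-yl]tetrahydro-2H-pyran-2-yl}phenol
Conditions: K2CO3 (0.5 equiv), MeOH, 0 °C → rt; pH 7 phosphate buffer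
Reagents that add atoms: none
Why: Carbonate-catalysed transesterification of the activated aryl ester with methanol, where short exposure at or below room temperature and a neutral quench avoid ionisation or quinone methide formation at the two 4-hydroxybenzylic C–O bonds, so no stereocentre is disturbed.

## Compound list

1 | 4'-hydroxyacetophenone | CC(=O)c1ccc(O)cc1 | starting material
2 | 4'-(TBSO)acetophenone | CC(=O)c1ccc(O[Si](C)(C)C(C)(C)C)cc1 | intermediate
3 | (±)-2-[4-(TBSO)phenyl]but-3-en-2-ol | C=CC(C)(O)c1ccc(O[Si](C)(C)C(C)(C)C)cc1 | intermediate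
4 | 2-[4-(TBSO)phenyl]buta-1,3-diene | C=CC(=C)c1ccc(O[Si](C)(C)C(C)(C)C)cc1 | intermediate
5 | acrolein | C=CC=O | starting material
6 | (1S)-4-[4-(TBSO)phenyl]cyclohex-3-ene-1-carbaldehyde | O=C[C@@H]1CC=C(c2ccc(O[Si](C)(C)C(C)(C)C)cc2)CC1 | intermediate
7 | 4-iodophenol | Oc1ccc(I)cc1 | starting material
8 | 4-iodophenyl pivalate | CC(C)(C)C(=O)Oc1ccc(I)cc1 | intermediate
9 | 4-(pivaloyloxy)phenylmagnesium chloride (LiCl complex) | CC(C)(C)C(=O)Oc1ccc([Mg]Cl)cc1 | intermediate
10 | aryl cyclohexenyl carbinol, (1S), both carbinol epimers | OC(c1ccc(OC(=O)C(C)(C)C)cc1)[C@@H]1CC=C(c2ccc(O[Si](C)(C)C(C)(C)C)cc2)CC1 | intermediate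
11 | (1S)-aryl cyclohexenyl ketone | O=C(c1ccc(OC(=O)C(C)(C)C)cc1)[C@@H]1CC=C(c2ccc(O[Si](C)(C)C(C)(C)C)cc2)CC1 | intermediate
12 | (R)-carbinol, (1S)-ring | O[C@@H](c1ccc(OC(=O)C(C)(C)C)cc1)[C@@H]1CC=C(c2ccc(O[Si](C)(C)C(C)(C)C)cc2)CC1 | intermediate
13 | MOM ether of 12 | COCO[C@@H](c1ccc(OC(=O)C(C)(C)C)cc1)[C@@H]1CC=C(c2ccc(O[Si](C)(C)C(C)(C)C)cc2)CC1 | intermediate
14 | oxocarbenium triflate | C=[O+][C@@H](c1ccc(OC(=O)C(C)(C)C)cc1)[C@@H]1CC=C(c2ccc(O[Si](C)(C)C(C)(C)C)cc2)CC1.[O-]S(=O)(=O)C(F)(F)F | intermediate
15 | bicyclic tertiary benzylic cation (triflate) | C1C[C+](c3ccc(O[Si](C)(C)C(C)(C)C)cc3)[C@@H]2C[C@H]1[C@H](c1ccc(OC(=O)C(C)(C)C)cc1)OC2.[O-]S(=O)(=O)C(F)(F)F | intermediate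
16 | (1S,2R,5S)-2,6-diaryl-3-oxabicyclo[3.3.1]non-6-ene | C1C=C(c3ccc(O[Si](C)(C)C(C)(C)C)cc3)[C@@H]2C[C@H]1[C@H](c1ccc(OC(=O)C(C)(C)C)cc1)OC2 | intermediate
17 | secondary ozonide of 16 (trioxolane carbons undefined) | C1C3OOC(O3)(c4ccc(O[Si](C)(C)C(C)(C)C)cc4)[C@@H]2C[C@H]1[C@H](c1ccc(OC(=O)C(C)(C)C)cc1)OC2 | intermediate
18 | (2R,3R,5R)-keto-aldehyde tetrahydropyran | O=CC[C@H]1C[C@@H](C(=O)c2ccc(O[Si](C)(C)C(C)(C)C)cc2)CO[C@H]1c1ccc(OC(=O)C(C)(C)C)cc1 | intermediate
19 | 4-hydroxybenzaldehyde | O=Cc1ccc(O)cc1 | starting material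
20 | 4-(TBSO)benzaldehyde | O=Cc1ccc(O[Si](C)(C)C(C)(C)C)cc1 | intermediate
21 | [4-(TBSO)phenyl]methanol | OCc1ccc(O[Si](C)(C)C(C)(C)C)cc1 | intermediate
22 | 4-(TBSO)benzyl PT sulfide | CC(C)(C)[Si](C)(C)Oc1ccc(CSc2nnnn2-c2ccccc2)cc1 | intermediate
23 | 4-(TBSO)benzyl PT sulfone | CC(C)(C)[Si](C)(C)Oc1ccc(CS(=O)(=O)c2nnnn2-c2ccccc2)cc1 | intermediate
24 | potassium salt of the carbanion of 23 | [K+].CC(C)(C)[Si](C)(C)Oc1ccc([CH-]S(=O)(=O)c2nnnn2-c2ccccc2)cc1 | intermediate
25 | (2R,3S,5R)-(E)-cinnamyl aryl ketone | CC(C)(C)[Si](C)(C)Oc1ccc(/C=C/C[C@H]2C[C@@H](C(=O)c3ccc(O[Si](C)(C)C(C)(C)C)cc3)CO[C@H]2c2ccc(OC(=O)C(C)(C)C)cc2)cc1 | intermediate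
26 | protected (R)-carbinol | CC(C)(C)[Si](C)(C)Oc1ccc(/C=C/C[C@H]2C[C@@H]([C@@H](O)c3ccc(O[Si](C)(C)C(C)(C)C)cc3)CO[C@H]2c2ccc(OC(=O)C(C)(C)C)cc2)cc1 | intermediate
27 | bis-phenol mono-pivalate | Oc1ccc(/C=C/C[C@H]2C[C@@H]([C@@H](O)c3ccc(O)cc3)CO[C@H]2c2ccc(OC(=O)C(C)(C)C)cc2)cc1 | intermediate
28 | CNP0182155.1 | Oc1ccc(/C=C/C[C@H]2C[C@@H]([C@@H](O)c3ccc(O)cc3)CO[C@H]2c2ccc(O)cc2)cc1 | target

## Step count and risks

Total step count: 19.
Longest linear sequence: 14 steps (1 → 2 → 3 → 4 → 6 → 10 → 11 → 12 → 13 → 16 → 18 → 25 → 26 → 27 → 28).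

**Step 10 (Prins bicyclisation).** Three processes may outrun ring closure: silylation of the inner acetal oxygen with loss of the whole MOM group, silyl loss from the cationic intermediate, and cationic oligomerisation of the electron-rich styrene.

**Step 16 (Julia–Kocienski olefination).** A semi-stabilised benzylic sulfonyl anion may show incomplete E selectivity with an unbranched aliphatic aldehyde. Base-induced epimerisation at C5 or intramolecular aldol reaction of the keto-aldehyde may also lower the outcome.
The fallback sets out from 18 and comes back at 25. It replaces carbanion chemistry with neutral alkene metathesis. Aldehyde-selective methylenation of 18 (CH2I2, Zn, Ti(OiPr)4, THF, rt) leaves the aryl ketone alone and gives 4-{(2R,3S,5R)-3-allyl-5-[4-(TBSO)benzoyl]tetrahydro-2H-pyran-2-yl}phenyl pivalate F1. The partner, 4-(tert-butyldimethylsilyloxy)styrene F2, is made from 20 by Wittig methylenation (Ph3P=CH2, THF, 0 °C). Cross metathesis of F1 with excess F2 (second-generation Hoveyda–Grubbs catalyst, CH2Cl2, 40 °C) should give the thermodynamically preferred (E)-alkene 25.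

**Step 4 (organocatalytic Diels–Alder).** The electron-rich diene may polymerise or dimerise in the acidic aqueous medium, facial selectivity may be only moderate, and the aldehyde may partly epimerise before use.
The fallback sets out from 4 and comes back at 11. It uses a covalent chiral auxiliary and bypasses the aldehyde altogether. (R)-4-Benzyloxazolidin-2-one is acylated (acryloyl chloride, Et3N, LiCl, THF) to (R)-3-acryloyl-4-benzyloxazolidin-2-one F3. The Et2AlCl-chelated s-cis imide, shielded on one face by the benzyl group, undergoes Diels–Alder reaction with 4 (CH2Cl2, −78 °C) to give the crystallisable (1S)-cycloadduct imide F4. Aminolysis (MeNH(OMe)·HCl, AlMe3, CH2Cl2, 0 °C) gives the (1S)-N-methoxy-N-methylamide F5. Addition of the arylmagnesium reagent 9 (THF, −40 → 0 °C) gives ketone 11 directly.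

Further compounds
F1 | step 16 | 4-{(2R,3S,5R)-3-allyl-5-[4-(TBSO)benzoyl]tetrahydro-2H-pyran-2-yl}phenyl pivalate | C=CC[C@H]1C[C@@H](C(=O)c2ccc(O[Si](C)(C)C(C)(C)C)cc2)CO[C@H]1c1ccc(OC(=O)C(C)(C)C)cc1
F2 | step 16 | 4-(tert-butyldimethylsilyloxy)styrene | C=Cc1ccc(O[Si](C)(C)C(C)(C)C)cc1
F3 | step 4 | (R)-3-acryloyl-4-benzyloxazolidin-2-one | C=CC(=O)N1C(=O)OC[C@H]1Cc1ccccc1
F4 | step 4 | (R)-4-benzyl-3-{[(1S)-4-(4-TBSO-phenyl)cyclohex-3-en-1-yl]carbonyl}oxazolidin-2-one | O=C([C@@H]1CC=C(c2ccc(O[Si](C)(C)C(C)(C)C)cc2)CC1)N1C(=O)OC[C@H]1Cc1ccccc1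
F5 | step 4 | (1S)-N-methoxy-N-methyl-4-(4-TBSO-phenyl)cyclohex-3-ene-1-carboxamide | CON(C)C(=O)[C@@H]1CC=C(c2ccc(O[Si](C)(C)C(C)(C)C)cc2)CC1
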